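**Plan**

- Retrosynthesis: the C2–C1' bond of the bicyclo[2.2.2]octenone is cut first (palladium allyl closure), then the C1'–alkenyl bond (alkenylchromium addition to an aldehyde), then C5–C2' (Claisen rearrangement); this leaves α-santonin, ethyl vinyl ether, 6-methylhept-5-en-2-one and methyl chloroformate.
- Forward: ring B and the lactone come intact from santonin; ring A is refunctionalised (oxygen put on C1, the C3 oxygen traded for the C5 arm and the C3–C4 alkene); the side chain is joined at C1'; the bridging ring C2, C1', C2', C5, C10, C1 closes last.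
- Enabling feature: C2 is a CH2 flanked by the C1 ketone and the C3–C4 alkene (C10 is quaternary, so C1 enolises only towards C2). It lies 1,4 across ring A from quaternary C5, whose β-arm C2'–C1' ends at a carbon allylic to the side-chain methylene.
- Stereochemistry: C6, C7, C10 and C11 are those of santonin. The C10 methyl steers the epoxide to the α-face, the resulting 1α-hydroxyl directs hydride to give the 3β-carbinol, and its suprafacial Claisen shift sets C5 cis to the C10 methyl. C2 and C1' are set in the closure.

Key step: step 10

Remark: ring carbons carry santonin (eudesmane) numbers, and C2' (on C5) and C1' are the two carbons of the new bridge. Compounds 14 and 16 are used as mixtures of C1' epimers, on the assumption that the allylpalladium intermediate of step 10 exchanges its two faces.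

Step 1
Reactants: 1 α-santonin
Product: 2 1α,2α-epoxy-3-oxoeudesm-4-en-6α,12-olide
Conditions: t-BuOOH (decane), DBU, CH2Cl2, 0 °C → rt
Reagents that add atoms: tert-butyl hydroperoxide, CC(C)(C)OO
Why: Weitz–Scheffer nucleophilic epoxidation: the tert-butylperoxide anion adds to C1 of the disubstituted C1–C2 enone (the tetrasubstituted C4–C5 enone is too hindered) from the α-face opposite the C10 methyl and the enolate closes the 1α,2α-epoxide, while the non-nucleophilic base spares the lactone.

Step 2
Reactants: 2 1α,2α-epoxy-3-oxoeudesm-4-en-6α,12-olide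
Product: 4 1α-hydroxy-3-oxoeudesm-4-en-6α,12-olide, via 2β-phenylseleno-1α-hydroxy ketone 3 (not isolated)
Conditions: (PhSe)2, NaBH4, EtOH, 0 °C, then AcOH; 0 °C → rt
Reagents that add atoms: none
Why: Organoselenium reduction of an α,β-epoxy ketone: the soft phenylselenolate opens the epoxide by SN2 attack at C2 and a second selenolate removes selenium from the α-seleno ketone, so only the C2–O bond is cleaved, the 1α-hydroxyl keeps its configuration, and the enone and lactone, which a single-electron reductant would attack, are left alone.

Step 3
Reactants: 4 1α-hydroxy-3-oxoeudesm-4-en-6α,12-olide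
Product: 6 1α,3β-dihydroxyeudesm-4-en-6α,12-olide, via O1-diacetoxyborohydride adduct 5 (not isolated)
Conditions: Me4NBH(OAc)3, MeCN–AcOH (1:1), −30 → −20 °C
Reagents that add atoms: none
Why: Saksena–Evans hydroxyl-directed reduction: the axial 1α-hydroxyl displaces an acetate on boron and the bound hydride is delivered inside the molecule to the α-face of the C3 carbonyl, which sets the 3β-carbinol (1,3-anti diol) and avoids conjugate reduction.

Step 4
Reactants: 6 1α,3β-dihydroxyeudesm-4-en-6α,12-olide; 7 ethyl vinyl ether
Product: 8 1α-hydroxy-3β-(vinyloxy)eudesm-4-en-6α,12-olide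
Conditions: Hg(OAc)2 (20 mol%), ethyl vinyl ether as solvent, reflux
Reagents that add atoms: none
Why: Mercury-catalysed transfer vinylation (transetherification): the pseudo-equatorial allylic 3β-hydroxyl should exchange much faster than the axial 1α-hydroxyl, which is neopentylic next to quaternary C10, so the vinyl ether should form at O3 alone.

Step 5
Reactants: 8 1α-hydroxy-3β-(vinyloxy)eudesm-4-en-6α,12-olide
Product: 9 1α-hydroxy-5β-(2-oxoethyl)eudesm-3-en-6α,12-olide
Conditions: PhMe, Et3N (trace), sealed tube, 170 °C
Reagents that add atoms: none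
Why: Claisen rearrangement: the [3,3] shift is suprafacial, so the C3–O bond on the β-face is exchanged for the C5–C2' bond on the same face, which builds quaternary C5 with its arm cis to the C10 methyl, moves the alkene to C3–C4 and unveils the aldehyde at C1'.

Step 6
Reactants: 9 1α-hydroxy-5β-(2-oxoethyl)eudesm-3-en-6α,12-olide
Product: 10 1-oxo-5β-(2-oxoethyl)eudesm-3-en-6α,12-olide
Conditions: Dess–Martin periodinane, pyridine, CH2Cl2, 0 °C → rt
Reagents that add atoms: none
Why: Dess–Martin oxidation: the hindered secondary C1 alcohol is oxidised under buffered, nearly neutral conditions that should leave the aldehyde untouched and keep the new β,γ-unsaturated ketone from moving its alkene into conjugation.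

Step 7
Reactants: 11 6-methylhept-5-en-2-one
Product: 13 6-methylhepta-1,5-dien-2-yl trifluoromethanesulfonate, via lithium enolate 12 (not isolated)
Conditions: LiN(iPr)2, THF, −78 °C; then PhNTf2, −78 → 0 °C
Reagents that add atoms: N-phenylbis(trifluoromethanesulfonimide), O=S(=O)(N(c1ccccc1)S(=O)(=O)C(F)(F)F)C(F)(F)F
Why: Kinetic enolate O-triflation: the lithium amide removes a methyl proton at low temperature and PhNTf2 traps the less substituted enolate on oxygen, giving the 1,1-disubstituted alkenyl triflate.

Step 8
Reactants: 10 1-oxo-5β-(2-oxoethyl)eudesm-3-en-6α,12-olide; 13 6-methylhepta-1,5-dien-2-yl trifluoromethanesulfonate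
Product: 14 5β-(2-hydroxy-7-methyl-3-methylideneoct-6-en-1-yl)-1-oxoeudesm-3-en-6α,12-olide (both C1' epimers)
Conditions: CrCl2, NiCl2 (1 mol%), DMF, rt
Reagents that add atoms: none
Why: Nozaki–Hiyama–Kishi reaction: the alkenylchromium reagent made from the triflate, CrCl2 and catalytic NiCl2 adds to aldehydes only, so the C1 ketone and the lactone should survive; the carbinol centre C1' forms without control, which does not matter because it is erased in step 10.

Step 9
Reactants: 14 allylic alcohol (both C1' epimers); 15 methyl chloroformate
Product: 16 5β-[2-(methoxycarbonyloxy)-7-methyl-3-methylideneoct-6-en-1-yl]-1-oxoeudesm-3-en-6α,12-olide (both C1' epimers)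
Conditions: pyridine, DMAP (cat.), CH2Cl2, 0 °C
Reagents that add atoms: none
Why: Carbonate formation by acylation of the secondary allylic alcohol with a chloroformate under pyridine and DMAP catalysis, which is too mild to enolise the ketone or the lactone, installs the leaving group for ionisation by palladium.

Step 10
Reactants: 16 allylic methyl carbonate (both C1' epimers)
Product: 17 target, the bridged lactone with the C2'–C1' bridge on the β-face between C5 and C2 and the 6-methylhepta-1,5-dien-2-yl group on C1' syn to the C3–C4 alkene
Conditions: Pd(PPh3)4 (10 mol%), THF, 60 °C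
Reagents that add atoms: none
Why: Zerovalent palladium ionises the allylic carbonate with loss of CO2 to a 2-substituted π-allyl palladium cation spanning C1' and the terminal methylene, and the methoxide set free removes a proton from C2, which is both α to the C1 ketone and allylic to C3–C4, to give a delocalised, soft dienolate that attacks C1' on the face opposite palladium. The closest known reaction type is the Tsuji–Trost allylic alkylation of ketone enolates with allyl carbonates without added base, here in an intramolecular, bridging form. The ring C2, C1', C2', C5, C10, C1 (and with it the ring C2, C1', C2', C5, C4, C3) closes as a six-membered boat with the rest of the allyl unit outside the ring (exo), whereas attack at the methylene terminus would be an eight-membered closure. C2 can only take the bridge on the β-face because the arm is held on the β-face of C5; at C1' the two allyl faces exchange through the σ-allyl form at the methylene terminus, so both carbonate epimers should funnel into the transition state that puts the bulky alkenyl–palladium unit over the flat C3–C4 end of the dienolate and the hydrogen towards C1 and the C10 methyl, which leans over the bridge. The step needs C- over O-alkylation and α- over γ-attack: an O-allyl dienol ether would be re-ionised by the catalyst, attack through C4 would need a four-membered ring, and C1 can enolise only towards C2 because C10 is quaternary. The product has C2 at a bridgehead between ketone and alkene, so it can neither enolise nor move the alkene into conjugation.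

**Compound list**

1 | α-santonin (3-oxoeudesma-1,4-dien-6α,12-olide, 10β-methyl, 11S) | O=C1C=C[C@]2(C)CC[C@H]3[C@H](C)C(=O)O[C@@H]3C2=C1C | starting material
2 | 1α,2α-epoxy-3-oxoeudesm-4-en-6α,12-olide | O=C1[C@@H]4O[C@@H]4[C@]2(C)CC[C@H]3[C@H](C)C(=O)O[C@@H]3C2=C1C | intermediate
3 | 1α-hydroxy-2β-(phenylseleno)-3-oxoeudesm-4-en-6α,12-olide (not isolated) | O=C1[C@@H]([Se]c5ccccc5)[C@H](O)[C@]2(C)CC[C@H]3[C@H](C)C(=O)O[C@@H]3C2=C1C | intermediate
4 | 1α-hydroxy-3-oxoeudesm-4-en-6α,12-olide | O=C1C[C@H](O)[C@]2(C)CC[C@H]3[C@H](C)C(=O)O[C@@H]3C2=C1C | intermediate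
5 | tetramethylammonium salt of the diacetoxy(hydrido)borate bound to O1 of 4 (not isolated) | O=C1C[C@H](O[BH-](OC(C)=O)OC(C)=O)[C@]2(C)CC[C@H]3[C@H](C)C(=O)O[C@@H]3C2=C1C.C[N+](C)(C)C | intermediate
6 | 1α,3β-dihydroxyeudesm-4-en-6α,12-olide | O[C@H]1C[C@H](O)[C@]2(C)CC[C@H]3[C@H](C)C(=O)O[C@@H]3C2=C1C | intermediate
7 | ethyl vinyl ether | C=COCC | starting material
8 | 1α-hydroxy-3β-(vinyloxy)eudesm-4-en-6α,12-olide | C=CO[C@H]1C[C@H](O)[C@]2(C)CC[C@H]3[C@H](C)C(=O)O[C@@H]3C2=C1C | intermediate
9 | 1α-hydroxy-5β-(2-oxoethyl)eudesm-3-en-6α,12-olide (arm cis to the C10 methyl) | O=CC[C@@]23C(C)=CC[C@H](O)[C@]2(C)CC[C@H]1[C@H](C)C(=O)O[C@@H]13 | intermediate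
10 | 1-oxo-5β-(2-oxoethyl)eudesm-3-en-6α,12-olide | O=CC[C@@]23C(C)=CCC(=O)[C@]2(C)CC[C@H]1[C@H](C)C(=O)O[C@@H]13 | intermediate
11 | 6-methylhept-5-en-2-one | CC(=O)CCC=C(C)C | starting material
12 | lithium 6-methylhepta-1,5-dien-2-olate (not isolated) | [Li]OC(=C)CCC=C(C)C | intermediate
13 | 6-methylhepta-1,5-dien-2-yl trifluoromethanesulfonate | C=C(OS(=O)(=O)C(F)(F)F)CCC=C(C)C | intermediate
14 | 5β-(2-hydroxy-7-methyl-3-methylideneoct-6-en-1-yl)-1-oxoeudesm-3-en-6α,12-olide (both C1' epimers) | C=C(CCC=C(C)C)C(O)C[C@@]23C(C)=CCC(=O)[C@]2(C)CC[C@H]1[C@H](C)C(=O)O[C@@H]13 | intermediate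
15 | methyl chloroformate | COC(=O)Cl | starting material
16 | 5β-[2-(methoxycarbonyloxy)-7-methyl-3-methylideneoct-6-en-1-yl]-1-oxoeudesm-3-en-6α,12-olide (both C1' epimers) | C=C(CCC=C(C)C)C(OC(=O)OC)C[C@@]23C(C)=CCC(=O)[C@]2(C)CC[C@H]1[C@H](C)C(=O)O[C@@H]13 | intermediate
17 | target: 1-oxoeudesm-3-en-6α,12-olide bridged on the β-face from C5 through C2' and C1' to C2, C1' carrying the 6-methylhepta-1,5-dien-2-yl group syn to the C3–C4 alkene | C=C(CCC=C(C)C)[C@H]1C[C@@]23C(C)=C[C@@H]1C(=O)[C@]2(C)CC[C@H]1[C@H](C)C(=O)O[C@@H]13 | target

**Step count and risks**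

Total step count: 10. Longest linear sequence: 9 steps (steps 1–6 and 8–10 from α-santonin); step 7 is a one-step side branch.

The three steps most likely to fail:

Step 10. The internal allyl terminus is hindered, so the allylpalladium intermediate may lose a proton to a 1,3-diene before C2 attacks, the C3–C4 alkene may drift into conjugation with the ketone, or the closure may show poor facial selectivity at C1'. The fallback sets out from epoxy ketone 2 and returns to the route at 17. Treatment of 2 with N2H4·H2O and catalytic AcOH in MeOH (Wharton transposition) should pass through the epoxy hydrazone F1, which is not isolated, to 1α-hydroxyeudesma-2,4-dien-6α,12-olide F2. Oxidation of this allylic alcohol with MnO2 in CH2Cl2 should give 1-oxoeudesma-2,4-dien-6α,12-olide F3, a cyclohexa-2,4-dienone that quaternary C10 keeps from aromatising. Heating F3 in excess myrcene (C=CC(=C)CCC=C(C)C) should then form both bridge bonds, C2–C1' and C5–C2', in a Diels–Alder reaction. The dienone C2–C5 is the 4π partner and the vinyl group of myrcene the 2π partner; the electron-poor terminus C5 should take the CH2 end, and the endo rule should place the alkenyl group syn to the new C3–C4 alkene.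

Step 5. At the temperature needed to join two adjacent quaternary carbons, the allyl vinyl ether may instead lose acetaldehyde to give ring A dienes, or the new aldehyde may undergo a carbonyl-ene reaction with the C3–C4 alkene. The fallback sets out from diol 6 and returns at aldehyde 9. Heating 6 with N,N-dimethylacetamide dimethyl acetal in xylene (Eschenmoser–Claisen rearrangement) should form the ketene N,O-acetal F4 at O3 in the flask. This more electron-rich unit should rearrange at lower temperature to the dimethylamide F5, while the hindered 1α-hydroxyl exchanges reversibly and is restored on work-up. Cp2Zr(H)Cl in THF should then reduce the tertiary amide to aldehyde 9 without touching the lactone.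

Step 4. Site selectivity may be poor, with the C1 hydroxyl vinylated along with the C3 hydroxyl. The fallback sets out from diol 6 and returns at aldehyde 9. Both hydroxyls are vinylated on purpose with excess ethyl vinyl ether and Hg(OCOCF3)2 to give the bis(vinyl ether) F6. Heating should rearrange only the allylic O3 unit and leave the O1 vinyl ether as a protecting group in the 1α-vinyloxy aldehyde F7. Mild acid hydrolysis of this enol ether (pyridinium p-toluenesulfonate, acetone–water) should free the C1 hydroxyl and give 9.

**Further compounds**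

F1 | step 10 | 1α,2α-epoxy-3-hydrazonoeudesm-4-en-6α,12-olide (not isolated) | NN=C1[C@@H]4O[C@@H]4[C@]2(C)CC[C@H]3[C@H](C)C(=O)O[C@@H]3C2=C1C
F2 | step 10 | 1α-hydroxyeudesma-2,4-dien-6α,12-olide | C1=C[C@H](O)[C@]2(C)CC[C@H]3[C@H](C)C(=O)O[C@@H]3C2=C1C
F3 | step 10 | 1-oxoeudesma-2,4-dien-6α,12-olide | C1=CC(=O)[C@]2(C)CC[C@H]3[C@H](C)C(=O)O[C@@H]3C2=C1C
F4 | step 5 | 3β-[1-(dimethylamino)vinyloxy]-1α-hydroxyeudesm-4-en-6α,12-olide (not isolated) | C=C(N(C)C)O[C@H]1C[C@H](O)[C@]2(C)CC[C@H]3[C@H](C)C(=O)O[C@@H]3C2=C1C
F5 | step 5 | 5β-[2-(dimethylamino)-2-oxoethyl]-1α-hydroxyeudesm-3-en-6α,12-olide | CN(C)C(=O)C[C@@]23C(C)=CC[C@H](O)[C@]2(C)CC[C@H]1[C@H](C)C(=O)O[C@@H]13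
F6 | step 4 | 1α,3β-bis(vinyloxy)eudesm-4-en-6α,12-olide | C=CO[C@H]1C[C@H](OC=C)[C@]2(C)CC[C@H]3[C@H](C)C(=O)O[C@@H]3C2=C1C
F7 | step 4 | 5β-(2-oxoethyl)-1α-(vinyloxy)eudesm-3-en-6α,12-olide | O=CC[C@@]23C(C)=CC[C@H](OC=C)[C@]2(C)CC[C@H]1[C@H](C)C(=O)O[C@@H]13
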